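All runs come from a simulation for substances that don't exist.

I decided to rate these flasks by one count of minutes rather than by a full model. Substrate goes to intermediate and, reversibly, to dormant form; partner captures intermediate as target.

| flask | substrate | partner | remark | time |
|---|---|---|---|---|
| Friday's | 41 mM | 0.95 equiv | run made earlier |  |
| Thursday's | 20 mM | 0.95 equiv | run made earlier |  |
| Wednesday's | 82 mM | 0.95 equiv | run made earlier |  |
| maple | 41 mM (fed, over 25 min) | 0.950 equiv | all else is in the flask from the start; the feed brings no volume worth counting | 30 min |
| alder | 41 mM | 0.950 equiv (in portions, 5, over 25 min) | first portion at the start, last at 25 min | 30 min |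
| cedar | 41 mM | 0.950 equiv (fed, over 25 min) | all else is in the flask from the start; the feed brings no volume worth counting | 30 min |
| larch | 41 mM | 0.950 equiv | everything together at the start | 30 min |

| run | time / min | target / % | substrate / % |
|---|---|---|---|
| Friday's | 1.50 | 0.2 | 62.7 |
| Friday's | 5.00 | 0.8 | 31.5 |
| Friday's | 8.00 | 4.2 | 23.9 |
| Friday's | 12.0 | 4.9 | 21.3 |
| Friday's | 20.0 | 9.7 | 17.6 |
| Friday's | 25.0 | 13.6 | 16.1 |
| Friday's | 30.0 | 16.2 | 14.8 |
| Thursday's | 2.00 | 0.8 | 55.1 |
| Thursday's | 3.00 | 0 | 43.4 |
| Thursday's | 4.00 | 0.1 | 36.0 |
| Thursday's | 6.00 | 0.2 | 27.9 |
| Thursday's | 10.0 | 2.7 | 21.3 |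
| Thursday's | 15.0 | 3.5 | 18.8 |
| Thursday's | 25.0 | 8.0 | 15.8 |
| Wednesday's | 3.00 | 2.3 | 43.9 |
| Wednesday's | 6.00 | 2.6 | 27.6 |
| Wednesday's | 10.0 | 7.0 | 22.7 |
| Wednesday's | 15.0 | 11.2 | 19.8 |
| Wednesday's | 20.0 | 15.5 | 18.3 |
| Wednesday's | 25.0 | 19.1 | 16.3 |

(standard deviation of a reading: 0.5 percentage points)

- which flask leads in amount of target, in percent of the substrate charged ("all alike" within 1.5 percentage points) (maple / alder / cedar / larch / all alike)
- how much target is there at the end, in percent of the substrate charged: maple
- how much target is there at the end, in percent of the substrate charged: alder
- how much target is there at the end, in percent of the substrate charged: cedar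
- how much target is there at the end, in percent of the substrate charged: larch

- percent here means substrate units held: one homo product or self-condensation product counts as two
- steps thought possible: substrate -> intermediate; partner + intermediate -> target; 2 intermediate -> homo product; target <-> isomer of the product; substrate <-> dormant form; 2 substrate -> self-condensation product

I read a ladder from Friday's run, fastest rung first. Substrate fell to 62.7% at 1.50 min, a time constant of 3.21 min. Next came the lag of target: from 20.0 min to 30.0 min target climbed at 0.00650 /min, as a fraction of the charge, and that line runs back to zero at 5.08 min, later than the fall's time constant. Slowest was the later drain of substrate, with a time constant of 49.4 min, longer than the run. Substrate still fell from 31.5% at 5.00 min to 14.8% at 30.0 min, so the supply of intermediate was not steady, but I took the climb of target as a straight line after the lag, as a working assumption. Target reached 16.2% against partner charged at 0.95 equiv, so I held [partner] near its charge and treated capture as pseudo-first-order in intermediate.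

I called this slope the capture rate, the target gained per minute after the lag with the full partner charge present. Target is then that rate times the minutes after the lag, each weighted by the share of partner in the flask. Integrating cedar's rising share gave 17.0 min, so 11.1%. Alder's stairs gave 16.5 min, so 10.7%. In maple the mean substrate arrives 12.5 min late, leaving 12.4 min, so 8.06%. Larch repeats Friday's run, so I expected 16.2%.

The forecast put larch first, with maple 10%, alder 11.3%, cedar 10.2% and larch 16.4%, saying “Withholding partner loses capture time”. My maple stood lower than its figure and my cedar higher.

The flasks gave larch first: maple 8.67%, alder 11.8%, cedar 12.1%, larch 15.6%.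

    substrate → intermediate (k = 0.0620 /min)
    partner + intermediate → target (k = 0.790 /M/min)
    2 intermediate → homo product (k = 0.550 /M/min)
    target ⇌ isomer of the product (K = 3.20, k = 0.00510 /min)
    substrate ⇌ dormant form (K = 2.20, k = 0.270 /min)
    2 substrate → self-condensation product (k = 0.00630 /M/min)

Divided by the capture rate, cedar's target is 18.6 min against my 17.0 min, and maple's is 13.3 min against my 12.4 min. Larch captured from the start and ended with homo product at 5.74%, while cedar, its partner fed in, ended at 7.42%. Maple ended with dormant form at 47.1% against larch's 38.1%. Larch's lead over cedar is 3.5 percentage points, and larch stopped at 21.2 min has moved by 5 points, so with cedar still read at 30 min that is the kind of change that would overturn the forecast.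

With larch's partner cut to 0.240 equiv, the weight on its minutes is 0.253, and the capture rate gives 4.09%. The computed flask holds 4.72%.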